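**Retrosynthetic overview**
1. Target 11 ⇒ desilylation and O‑methylation of the 5‑hydroxy‑6‑prenyl isoflav‑3‑ene 9; the single free 5‑OH first carries the prenyl precursor, then the methyl.
2. C6‑prenyl ⇒ aromatic Claisen rearrangement of the 5‑O‑(1,1‑dimethylallyl) ether 8; C6 is the only open ortho position.
3. Ring C (C3–C4 and O1–C2 bonds) ⇒ one‑step Petasis / o‑quinone‑methide / oxa‑6π annulation of the mirror‑symmetric aldehyde 2 with the α‑arylvinyl boronate 6. This step differentiates the two equivalent ortho‑OH groups.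
4. 2 ⇐ 2,4,6‑trihydroxybenzaldehyde (ring A); 6 ⇐ 2',4'‑dihydroxyacetophenone (ring B) via its vinyl triflate.
5. Ring order: A and B are bought; C is the only ring formed, in the key step.

Assumption: the target has no stereocentre (the only ring alkene is endocyclic), so "single enantiomer" needs no stereocontrol. All steps after ring C is formed are kept non‑acidic, because 2'‑hydroxyisoflav‑3‑enes are prone to acid‑promoted cyclisation.

---

**Step 1**
Reactants: 1, 2,4,6‑trihydroxybenzaldehyde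
Product: 2, 2,6‑dihydroxy‑4‑(triisopropylsilyloxy)benzaldehyde
Conditions: TIPSCl (1.05 equiv), imidazole, DMF, 0 °C → rt
Reagents that add atoms: TIPSCl, CC(C)[Si](Cl)(C(C)C)C(C)C
Why: Chemoselective silyl ether formation; the 4‑OH is the only phenol not hydrogen‑bonded to and flanked by the CHO, so it silylates first and the product keeps its mirror symmetry.

**Step 2**
Reactants: 3, 1‑(2,4‑dihydroxyphenyl)ethan‑1‑one (2',4'‑dihydroxyacetophenone)
Product: 4, 1‑[2,4‑bis(tert‑butyldimethylsilyloxy)phenyl]ethan‑1‑one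
Conditions: TBSCl (2.5 equiv), imidazole, DMAP (cat.), DMF, 40 °C
Reagents that add atoms: TBSCl, CC(C)(C)[Si](C)(C)Cl
Why: Exhaustive phenol silylation; DMAP and mild heating overcome the chelated 2‑OH.

**Step 3**
Reactants: 4, 1‑[2,4‑bis(TBS‑oxy)phenyl]ethan‑1‑one
Product: 5, 1‑[2,4‑bis(TBS‑oxy)phenyl]vinyl trifluoromethanesulfonate
Conditions: Tf2O (1.2 equiv), 2,6‑di‑tert‑butyl‑4‑methylpyridine, CH2Cl2, 0 °C → rt; used crude
Reagents that add atoms: Tf2O, O=S(=O)(OS(=O)(=O)C(F)(F)F)C(F)(F)F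
Why: Vinyl triflate formation by O‑triflation of the aryl methyl ketone and loss of an α‑proton (hindered‑pyridine method); no free enolate is generated, which avoids O→O silyl migration from the 2'‑OTBS group.

**Step 4**
Reactants: 5, 1‑[2,4‑bis(TBS‑oxy)phenyl]vinyl triflate
Product: 6, 2‑{1‑[2,4‑bis(TBS‑oxy)phenyl]vinyl}‑4,4,5,5‑tetramethyl‑1,3,2‑dioxaborolane
Conditions: B2pin2, PdCl2(PPh3)2 (3 mol%), PPh3, KOPh, toluene, 50 °C
Reagents that add atoms: B2pin2, CC1(C)OB(B2OC(C)(C)C(C)(C)O2)OC1(C)C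
Why: Miyaura borylation of an alkenyl triflate (oxidative addition, B–B transmetalation, reductive elimination) under mild base that tolerates aryl silyl ethers.

**Step 5 (key step)**
Reactants: 2, 2,6‑dihydroxy‑4‑(TIPS‑oxy)benzaldehyde; 6, α‑arylvinyl pinacol boronate
Product: 7, 3‑[2,4‑bis(TBS‑oxy)phenyl]‑7‑(TIPS‑oxy)‑2H‑chromen‑5‑ol
Conditions: Bn2NH (1.0 equiv), 1,4‑dioxane, 90 °C, Ar
Reagents that add atoms: none (both partners are numbered reactants; the amine is released)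
Why: Proposed new method: Bn2NH and the aldehyde of 2 give an ortho‑hydroxy iminium; a phenoxide–boron ate complex delivers the 1‑arylvinyl group to the iminium carbon (Petasis borono‑Mannich); at 90 °C the electron‑rich Mannich base expels Bn2NH to give a dearomatised vinyl o‑quinone methide, which closes by oxa‑6π electrocyclisation onto the terminal CH2 to the 3‑aryl‑2H‑chromene. Because the two ortho‑OH groups of 2 are symmetry‑equivalent, only one regioisomer can form, and the untouched one becomes the unique 5‑OH. The closest known reaction is the amine‑mediated Petasis 2H‑chromene annulation of salicylaldehydes with β‑substituted alkenylboronic acids, extended here to an α‑aryl vinyl pinacol boronate and a 2,6‑dihydroxybenzaldehyde.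

**Step 6**
Reactants: 7, 3‑[2,4‑bis(TBS‑oxy)phenyl]‑7‑(TIPS‑oxy)‑2H‑chromen‑5‑ol
Product: 8, 3‑[2,4‑bis(TBS‑oxy)phenyl]‑5‑[(2‑methylbut‑3‑en‑2‑yl)oxy]‑7‑(TIPS‑oxy)‑2H‑chromene
Conditions: tert‑butyl (2‑methylbut‑3‑en‑2‑yl) carbonate (1.5 equiv), Pd(PPh3)4 (5 mol%), THF, 0 °C; Pd removed before the next step
Reagents that add atoms: tert‑butyl (2‑methylbut‑3‑en‑2‑yl) carbonate, C=CC(C)(C)OC(=O)OC(C)(C)C (if not purchased, one step from 2‑methylbut‑3‑en‑2‑ol and Boc2O)
Why: Tsuji–Trost O‑allylation; under kinetic, low‑temperature conditions the phenoxide attacks the more substituted terminus of the π‑(dimethylallyl)Pd complex to give the tertiary ether, and 5‑OH is the only free hydroxyl.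

**Step 7**
Reactants: 8, the 5‑O‑(1,1‑dimethylallyl) ether
Product: 9, 3‑[2,4‑bis(TBS‑oxy)phenyl]‑6‑(3‑methylbut‑2‑en‑1‑yl)‑7‑(TIPS‑oxy)‑2H‑chromen‑5‑ol
Conditions: toluene, 110 °C, Ar
Reagents that add atoms: none
Why: Aromatic Claisen [3,3] rearrangement through a dearomatised dienone; C4a is quaternary, so the allyl unit is delivered, with inversion to the normal prenyl group, only to C6, and tautomerisation restores the phenol.

**Step 8**
Reactants: 9, the 6‑prenyl‑chromen‑5‑ol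
Product: 10, 3‑[2,4‑bis(TBS‑oxy)phenyl]‑5‑methoxy‑6‑(3‑methylbut‑2‑en‑1‑yl)‑7‑(TIPS‑oxy)‑2H‑chromene
Conditions: MeI (3 equiv), K2CO3, acetone, 50 °C
Reagents that add atoms: MeI, CI
Why: Williamson O‑methylation of the only free phenol; aryl silyl ethers tolerate anhydrous K2CO3/acetone.

**Step 9**
Reactants: 10, the tris‑silyl ether
Product: 11, dehydroglyasperin C, 4‑[7‑hydroxy‑5‑methoxy‑6‑(3‑methylbut‑2‑en‑1‑yl)‑2H‑chromen‑3‑yl]benzene‑1,3‑diol
Conditions: TBAF (3.5 equiv), AcOH (3.5 equiv), THF, 0 °C → rt, Ar; pH 7 work‑up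
Reagents that add atoms: none
Why: Fluoride‑mediated cleavage of all three aryl silyl ethers; AcOH buffering avoids oxidation of the free phenoxides, and no acid is used that could cyclise the 2'‑OH or 7‑OH onto the alkenes.

---

**Compound list**
1 | 2,4,6‑trihydroxybenzaldehyde | O=Cc1c(O)cc(O)cc1O | starting material
2 | 2,6‑dihydroxy‑4‑(triisopropylsilyloxy)benzaldehyde | O=Cc1c(O)cc(O[Si](C(C)C)(C(C)C)C(C)C)cc1O | intermediate
3 | 2',4'‑dihydroxyacetophenone | CC(=O)c1ccc(O)cc1O | starting material (bulk resorcinol‑derived aromatic feedstock)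
4 | 1‑[2,4‑bis(TBS‑oxy)phenyl]ethan‑1‑one | CC(=O)c1ccc(O[Si](C)(C)C(C)(C)C)cc1O[Si](C)(C)C(C)(C)C | intermediate
5 | 1‑[2,4‑bis(TBS‑oxy)phenyl]vinyl triflate | C=C(OS(=O)(=O)C(F)(F)F)c1ccc(O[Si](C)(C)C(C)(C)C)cc1O[Si](C)(C)C(C)(C)C | intermediate
6 | 2‑{1‑[2,4‑bis(TBS‑oxy)phenyl]vinyl}‑4,4,5,5‑tetramethyl‑1,3,2‑dioxaborolane | C=C(B1OC(C)(C)C(C)(C)O1)c1ccc(O[Si](C)(C)C(C)(C)C)cc1O[Si](C)(C)C(C)(C)C | intermediate
7 | 3‑[2,4‑bis(TBS‑oxy)phenyl]‑7‑(TIPS‑oxy)‑2H‑chromen‑5‑ol | Oc1cc(O[Si](C(C)C)(C(C)C)C(C)C)cc2c1C=C(c1ccc(O[Si](C)(C)C(C)(C)C)cc1O[Si](C)(C)C(C)(C)C)CO2 | intermediate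
8 | 3‑[2,4‑bis(TBS‑oxy)phenyl]‑5‑[(2‑methylbut‑3‑en‑2‑yl)oxy]‑7‑(TIPS‑oxy)‑2H‑chromene | C=CC(C)(C)Oc1cc(O[Si](C(C)C)(C(C)C)C(C)C)cc2c1C=C(c1ccc(O[Si](C)(C)C(C)(C)C)cc1O[Si](C)(C)C(C)(C)C)CO2 | intermediate
9 | 3‑[2,4‑bis(TBS‑oxy)phenyl]‑6‑(3‑methylbut‑2‑en‑1‑yl)‑7‑(TIPS‑oxy)‑2H‑chromen‑5‑ol | Oc1c(CC=C(C)C)c(O[Si](C(C)C)(C(C)C)C(C)C)cc2c1C=C(c1ccc(O[Si](C)(C)C(C)(C)C)cc1O[Si](C)(C)C(C)(C)C)CO2 | intermediate
10 | 3‑[2,4‑bis(TBS‑oxy)phenyl]‑5‑methoxy‑6‑(3‑methylbut‑2‑en‑1‑yl)‑7‑(TIPS‑oxy)‑2H‑chromene | COc1c(CC=C(C)C)c(O[Si](C(C)C)(C(C)C)C(C)C)cc2c1C=C(c1ccc(O[Si](C)(C)C(C)(C)C)cc1O[Si](C)(C)C(C)(C)C)CO2 | intermediate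
11 | Dehydroglyasperin C | COc1c2c(cc(O)c1CC=C(C)C)OCC(c1ccc(O)cc1O)=C2 | target (achiral)

---

**Total steps:** 9
**Longest linear sequence:** 8 (3 → 4 → 5 → 6 → 7 → 8 → 9 → 10 → 11; the ring‑A branch 1 → 2 joins at step 5)

**Steps most likely to fail, with fallbacks**
1. Step 5 (annulation): the hindered α‑arylvinyl transfer may be slow, or the boronate may protodeboronate. Fallback: Nozaki–Hiyama–Kishi (CrCl2/NiCl2) addition of vinyl triflate 5 to aldehyde 2 to give the o‑hydroxybenzylic allylic alcohol, then thermal dehydrative o‑quinone‑methide/oxa‑6π closure to 7. This uses the same symmetric aldehyde, needs no boron or amine, and removes step 4.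
2. Step 3 (vinyl triflate): the electron‑rich α‑arylvinyl triflate may ionise or lose silyl groups. Fallback: make 6 without ketone chemistry, from 4‑bromoresorcinol by bis‑silylation and Pd‑catalysed mono‑Suzuki coupling with 1,1‑bis(pinacolboryl)ethene.
3. Step 6 (O‑tert‑prenylation): the hindered 5‑OH may give the linear prenyl ether, or Pd(0) may engage the chromene allylic ether. Fallback: direct ortho‑C‑prenylation of the sodium phenoxide of 7 (NaH, toluene, prenyl bromide) to give 9 in one step, replacing the ether/[3,3] sequence with C‑alkylation.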